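**Retrosynthetic overview**
1. The last bond is the C11–O aryl ether (Mitsunobu reaction of isofraxidin 17 with alcohol 16); C8=C12 comes from the C8 ketone of 14, and the C2 acetoxy group is equilibrated to its equatorial position.
2. Ring A is opened at C1–C10 and C11 is removed at C9–C11: the cis-fused keto alcohol 14 goes back to the monocyclic bis-enone 11 plus formaldehyde (stannane-mediated reductive β,β'-radical cyclization, then aldol reaction of the tin enolate).
3. Enabling feature: the quaternary C10 is the β-carbon of the C8 carbonyl (C8–C9–C10, ring B) and is bonded to C1, the β-carbon of the C3 carbonyl (C3–C2(OAc)–C1, ring A); the quaternary C4 lets the 2,3-dione enolise only toward C1, so the 2-acetoxy enone forms regiospecifically.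
4. 11 comes from a C4–C5 bond made by Ireland–Claisen rearrangement of (R)-2-methylcyclohex-2-enyl isobutyrate (C–O to C–C chirality transfer), C2/C1 from a 1-ethoxyvinyl stannane, and the C8 oxygen from allylic oxidation.
5. Order of rings: ring B comes from 2-methylcyclohex-2-enone (1), the two coumarin rings from isofraxidin (17); ring A is the only ring closed in the route, in step 7.

Key step: step 7

Remark: drimane numbering is used (C1–C10 decalin, C11 = CH2O, C12 = exocyclic CH2); read from the SMILES, the decalin is cis-fused, with H-5, CH3-10 and C11 on one face and the C2 acetoxy group on the other, and the route is designed for this configuration.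

Step 1
Reactants: 1 2-methylcyclohex-2-en-1-one
Product: 2 (R)-2-methylcyclohex-2-en-1-ol
Conditions: (S)-2-methyl-CBS-oxazaborolidine (10 mol%), BH3·SMe2, THF, −20 °C
Reagents that add atoms: none
Why: Corey–Bakshi–Shibata reduction: hydride is delivered to the ketone face set by the larger 2-methylalkenyl side against the ring CH2, which with the S catalyst should give the R allylic alcohol by 1,2-reduction.

Step 2
Reactants: 2 (R)-2-methylcyclohex-2-en-1-ol
Product: 3 (R)-2-methylcyclohex-2-en-1-yl 2-methylpropanoate
Conditions: i-PrCOCl, Et3N, DMAP (cat.), CH2Cl2, 0 °C to rt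
Reagents that add atoms: isobutyryl chloride, CC(C)C(Cl)=O
Why: Nucleophile-catalysed acylation of the secondary allylic alcohol with an acid chloride, with retention at the carbinol carbon.

Step 3
Reactants: 3 (R)-2-methylcyclohex-2-en-1-yl 2-methylpropanoate
Product: 6 2-methyl-2-[(1S)-2-methylcyclohex-2-en-1-yl]propanoic acid, via silyl ketene acetal 4 (not isolated), via trimethylsilyl ester 5 (not isolated)
Conditions: LiN(i-Pr)2, THF, −78 °C; Me3SiCl; warm to 60 °C; cold dilute aq. HCl work-up
Reagents that add atoms: none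
Why: Ireland–Claisen rearrangement: the tetrasubstituted silyl ketene acetal (no enolate geometry issue) rearranges suprafacially over the cyclohexenyl allyl unit, so the new C4–C5 bond forms on the face from which the C9–O bond leaves, the carbinol configuration is transferred to C5 (S), and the silyl ester is cleaved on work-up.

Step 4
Reactants: 6 2-methyl-2-[(1S)-2-methylcyclohex-2-en-1-yl]propanoic acid
Product: 9 4-methyl-4-[(1S)-2-methylcyclohex-2-en-1-yl]pentane-2,3-dione, via acid chloride 7 (not isolated), via 2-ethoxy enone 8 (not isolated)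
Conditions: Me2C=C(Cl)NMe2, CH2Cl2, 0 °C; then Bu3SnC(OEt)=CH2, PdCl2(PPh3)2 (cat.), PhMe, 80 °C; then 1 M HCl, THF, rt
Reagents that add atoms: tributyl(1-ethoxyvinyl)stannane, CCCC[Sn](CCCC)(CCCC)C(=C)OCC; water, O
Why: Stille acylation of the acid chloride with the 1-ethoxyvinyl stannane (an acetyl-anion equivalent) and hydrolysis of the enol ether should give the 1,2-dione; C4 is quaternary, so nothing can enolise toward C5 and the stereocentre is safe.

Step 5
Reactants: 9 4-methyl-4-[(1S)-2-methylcyclohex-2-en-1-yl]pentane-2,3-dione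
Product: 10 4-methyl-4-[(1S)-2-methyl-4-oxocyclohex-2-en-1-yl]pentane-2,3-dione
Conditions: CrO3, 3,5-dimethylpyrazole, CH2Cl2, −20 °C
Reagents that add atoms: chromium trioxide, O=[Cr](=O)=O
Why: Allylic oxidation by the CrO3–3,5-dimethylpyrazole complex at the ring CH2 (C8) next to the alkene CH, the usual outcome for 1-methylcyclohexenes, should give the 3-methylcyclohex-2-enone unit of ring B without touching C5.

Step 6
Reactants: 10 4-methyl-4-[(1S)-2-methyl-4-oxocyclohex-2-en-1-yl]pentane-2,3-dione
Product: 11 4-methyl-4-[(1S)-2-methyl-4-oxocyclohex-2-en-1-yl]-3-oxopent-1-en-2-yl acetate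
Conditions: Ac2O, Et3N, DMAP (cat.), CH2Cl2, −20 °C
Reagents that add atoms: acetic anhydride, CC(=O)OC(C)=O
Why: O-Acylation of the dione enolate, which can form only toward the methyl group because C4 is quaternary, gives the 2-acetoxy enone (a captodative alkene) regiospecifically; the low temperature keeps the enolate from adding to the ring enone.

Step 7
Reactants: 11 4-methyl-4-[(1S)-2-methyl-4-oxocyclohex-2-en-1-yl]-3-oxopent-1-en-2-yl acetate
Product: 14 (4aS,5S,8aS)-5-(hydroxymethyl)-1,1,4a-trimethyl-2,6-dioxodecahydronaphthalen-3-yl acetate (both C-3 epimers), via tin enolate 12 (not isolated), via tin aldolate 13 (not isolated)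
Conditions: Bu3SnH (slow addition), AIBN (cat.), PhH, 80 °C; then CH2O (monomer), THF, −78 °C to rt; H2O
Reagents that add atoms: formaldehyde, C=O
Why: Proposed new method: Bu3Sn• should add reversibly to the oxygen of the ring-B enone, the less hindered carbonyl, to give an allylic O-stannyl ketyl whose C10 terminus adds to the unsubstituted C1 of the captodative 2-acetoxy enone; the C2 radical then takes H from Bu3SnH, ring B is left as its tributyltin enolate, and formaldehyde is added at C9. The closest known reaction type is the stannane-mediated coupling of the β-carbons of two tethered activated alkenes through allylic O-stannyl ketyls, combined with aldol capture of tin enolates made by radical conjugate reduction. Ring A closes by the C10–C1 bond in the 6-endo-trig mode, since attack at the fully substituted, acetoxy-bearing C2 (5-exo) is blocked and electronically mismatched. At C10 the allylic 1,2-strain between the ring methyl and the quaternary C4 holds the side chain at C5 pseudoaxial, so C1 bonds on the side-chain face and the ring fusion is cis; at C9 formaldehyde enters on the convex face of the cis-bicycle, anti to C1; C2 is set without control by hydrogen transfer and is corrected in step 9. The step needs the chain to run through the ring ketyl and not through the side-chain enone or plain conjugate reduction: the C3 carbonyl is shielded by the quaternary C4, ketyl formation is reversible, slow stannane addition keeps hydrogen transfer slow, and only the ring ketyl has a fast, polarity-matched addition to a terminal CH2.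

Step 8
Reactants: 14 (4aS,5S,8aS)-5-(hydroxymethyl)-1,1,4a-trimethyl-2,6-dioxodecahydronaphthalen-3-yl acetate (both C-3 epimers)
Product: 15 (4aS,5S,8aS)-5-(hydroxymethyl)-1,1,4a-trimethyl-6-methylidene-2-oxodecahydronaphthalen-3-yl acetate (both C-3 epimers)
Conditions: Zn, CH2Br2, TiCl4, THF/CH2Cl2, 0 °C to rt
Reagents that add atoms: dibromomethane, BrCBr
Why: Takai–Lombardo methylenation is non-basic, so the β-hydroxy ketone should neither eliminate nor epimerise at C9, and it should select the C8 ketone over the C3 ketone, which is shielded by the quaternary C4 and the acetoxy-bearing C2.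

Step 9
Reactants: 15 (4aS,5S,8aS)-5-(hydroxymethyl)-1,1,4a-trimethyl-6-methylidene-2-oxodecahydronaphthalen-3-yl acetate (both C-3 epimers)
Product: 16 (3R,4aS,5S,8aS)-5-(hydroxymethyl)-1,1,4a-trimethyl-6-methylidene-2-oxodecahydronaphthalen-3-yl acetate
Conditions: KOAc, AcOH, 60 °C
Reagents that add atoms: none
Why: Reversible enolisation of the α-acetoxy ketone toward C2 (thermodynamic control) should give the epimer with the equatorial acetoxy group, away from the syn-axial C10 and C4 methyls of ring A; C9 is no longer enolisable.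

Step 10
Reactants: 16 (3R,4aS,5S,8aS)-5-(hydroxymethyl)-1,1,4a-trimethyl-6-methylidene-2-oxodecahydronaphthalen-3-yl acetate; 17 isofraxidin (7-hydroxy-6,8-dimethoxy-2H-chromen-2-one)
Product: 18 (3R,4aS,5S,8aS)-5-{[(6,8-dimethoxy-2-oxo-2H-chromen-7-yl)oxy]methyl}-1,1,4a-trimethyl-6-methylidene-2-oxodecahydronaphthalen-3-yl acetate
Conditions: PPh3, DIAD, THF, 0 °C to rt
Reagents that add atoms: none
Why: Mitsunobu etherification of the primary alcohol with the acidic 7-hydroxyl of the coumarin under neutral conditions, which the α-acetoxy ketone and the exocyclic alkene should tolerate; no stereocentre is involved.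

**Compound list**
1 | 2-methylcyclohex-2-en-1-one | CC1=CCCCC1=O | starting material
2 | (R)-2-methylcyclohex-2-en-1-ol | O[C@@H]1CCCC=C1C | intermediate
3 | (R)-2-methylcyclohex-2-en-1-yl 2-methylpropanoate | CC(C)C(=O)O[C@@H]1CCCC=C1C | intermediate
4 | trimethyl[(2-methyl-1-{[(1R)-2-methylcyclohex-2-en-1-yl]oxy}prop-1-en-1-yl)oxy]silane (silyl ketene acetal, not isolated) | CC(C)=C(O[Si](C)(C)C)O[C@@H]1CCCC=C1C | intermediate
5 | trimethylsilyl 2-methyl-2-[(1S)-2-methylcyclohex-2-en-1-yl]propanoate (not isolated) | CC1=CCCC[C@@H]1C(C)(C)C(=O)O[Si](C)(C)C | intermediate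
6 | 2-methyl-2-[(1S)-2-methylcyclohex-2-en-1-yl]propanoic acid | CC1=CCCC[C@@H]1C(C)(C)C(=O)O | intermediate
7 | 2-methyl-2-[(1S)-2-methylcyclohex-2-en-1-yl]propanoyl chloride (not isolated) | CC1=CCCC[C@@H]1C(C)(C)C(Cl)=O | intermediate
8 | 2-ethoxy-4-methyl-4-[(1S)-2-methylcyclohex-2-en-1-yl]pent-1-en-3-one (not isolated) | CC1=CCCC[C@@H]1C(C)(C)C(=O)C(=C)OCC | intermediate
9 | 4-methyl-4-[(1S)-2-methylcyclohex-2-en-1-yl]pentane-2,3-dione | CC1=CCCC[C@@H]1C(C)(C)C(=O)C(C)=O | intermediate
10 | 4-methyl-4-[(1S)-2-methyl-4-oxocyclohex-2-en-1-yl]pentane-2,3-dione | O=C1CC[C@H](C(C)(C)C(=O)C(C)=O)C(C)=C1 | intermediate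
11 | 4-methyl-4-[(1S)-2-methyl-4-oxocyclohex-2-en-1-yl]-3-oxopent-1-en-2-yl acetate (bis-enone) | O=C1CC[C@H](C(C)(C)C(=O)C(=C)OC(C)=O)C(C)=C1 | intermediate
12 | (4aS,8aS)-1,1,4a-trimethyl-2-oxo-6-[(tributylstannyl)oxy]-1,2,3,4,4a,7,8,8a-octahydronaphthalen-3-yl acetate (tin enolate, both C-3 epimers, not isolated) | CCCC[Sn](CCCC)(CCCC)OC1CC[C@@H]2C(C)(C)C(=O)C(OC(C)=O)C[C@]2(C)C=1 | intermediate
13 | (4aS,5S,8aS)-1,1,4a-trimethyl-2,6-dioxo-5-{[(tributylstannyl)oxy]methyl}decahydronaphthalen-3-yl acetate (tin aldolate, both C-3 epimers, not isolated) | O=C1CC[C@@H]2C(C)(C)C(=O)C(OC(C)=O)C[C@]2(C)[C@H]1CO[Sn](CCCC)(CCCC)CCCC | intermediate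
14 | (4aS,5S,8aS)-5-(hydroxymethyl)-1,1,4a-trimethyl-2,6-dioxodecahydronaphthalen-3-yl acetate (cis-fused, both C-3 epimers) | O=C1CC[C@@H]2C(C)(C)C(=O)C(OC(C)=O)C[C@]2(C)[C@H]1CO | intermediate
15 | (4aS,5S,8aS)-5-(hydroxymethyl)-1,1,4a-trimethyl-6-methylidene-2-oxodecahydronaphthalen-3-yl acetate (both C-3 epimers) | C=C1CC[C@@H]2C(C)(C)C(=O)C(OC(C)=O)C[C@]2(C)[C@H]1CO | intermediate
16 | (3R,4aS,5S,8aS)-5-(hydroxymethyl)-1,1,4a-trimethyl-6-methylidene-2-oxodecahydronaphthalen-3-yl acetate | C=C1CC[C@@H]2C(C)(C)C(=O)[C@H](OC(C)=O)C[C@]2(C)[C@H]1CO | intermediate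
17 | isofraxidin (7-hydroxy-6,8-dimethoxy-2H-chromen-2-one) | COc1cc2ccc(=O)oc2c(OC)c1O | starting material
18 | (3R,4aS,5S,8aS)-5-{[(6,8-dimethoxy-2-oxo-2H-chromen-7-yl)oxy]methyl}-1,1,4a-trimethyl-6-methylidene-2-oxodecahydronaphthalen-3-yl acetate (CNP0183157.2) | C=C1CC[C@@H]2C(C)(C)C(=O)[C@H](OC(C)=O)C[C@]2(C)[C@H]1COc1c(OC)cc2ccc(=O)oc2c1OC | target

Total step count: 10. Longest linear sequence: 10 steps (1 to 18).

**Steps most likely to fail**

Step 7 (key step, proposed new method). The stannyl radical chain may be carried by the side-chain ketyl, or hydrogen transfer may overtake ring closure, so that the tin enolate ends up in the wrong ring or no ring forms. The fallback uses known reaction types and sets out from 11. Conjugate addition of hydrogen iodide to the acetoxy enone (NaI, Me3SiCl, MeCN, −20 °C, then water) should give 1-iodo-4-methyl-4-[(1S)-2-methyl-4-oxocyclohex-2-en-1-yl]-3-oxopentan-2-yl acetate F1. With Et3B and air in PhH, iodine-atom abstraction gives the primary C1 radical, which cyclises 6-exo-trig onto C10 of the ring enone on the side-chain face. The resulting α-keto radical is captured by Et3B as the diethylboron enolate F2, which is hydroxymethylated by formaldehyde in the same flask. The fallback comes back to the route at 14.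

Step 8. Chemoselectivity between the two ketones may be lost, or the Lewis-acidic reagent may dehydrate the β-hydroxy ketone. The fallback sets out from 14. Silylation (t-BuMe2SiCl, imidazole, DMF) gives the silyl ether F3. Addition of Me3SiCH2Li/CeCl3 (THF, −78 °C) to the less hindered C8 ketone gives the β-hydroxysilane F4. HF·pyridine in MeCN then effects the Peterson elimination and removes the silyl ether in one operation. The fallback comes back at 15.

Step 10. Activation of the hindered primary alcohol may be slow and the doubly ortho-substituted phenol may attack poorly, so that the hydrazide is alkylated instead. The fallback sets out from 16. Triflation (Tf2O, 2,6-lutidine, CH2Cl2, −78 °C) gives the primary triflate F5. Displacement by the cesium salt of isofraxidin 17 (Cs2CO3, MeCN, 0 °C to rt) forms the ether by SN2 reaction. The fallback comes back at 18.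

Further compounds
F1 | step 7 | 1-iodo-4-methyl-4-[(1S)-2-methyl-4-oxocyclohex-2-en-1-yl]-3-oxopentan-2-yl acetate (both epimers at the acetoxy carbon) | O=C1CC[C@H](C(C)(C)C(=O)C(CI)OC(C)=O)C(C)=C1
F2 | step 7 | (4aS,8aS)-6-[(diethylboranyl)oxy]-1,1,4a-trimethyl-2-oxo-1,2,3,4,4a,7,8,8a-octahydronaphthalen-3-yl acetate (boron enolate, both C-3 epimers) | CCB(CC)OC1CC[C@@H]2C(C)(C)C(=O)C(OC(C)=O)C[C@]2(C)C=1
F3 | step 8 | (4aS,5S,8aS)-5-({[tert-butyl(dimethyl)silyl]oxy}methyl)-1,1,4a-trimethyl-2,6-dioxodecahydronaphthalen-3-yl acetate (both C-3 epimers) | O=C1CC[C@@H]2C(C)(C)C(=O)C(OC(C)=O)C[C@]2(C)[C@H]1CO[Si](C)(C)C(C)(C)C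
F4 | step 8 | (4aS,5S,8aS)-5-({[tert-butyl(dimethyl)silyl]oxy}methyl)-6-hydroxy-1,1,4a-trimethyl-2-oxo-6-[(trimethylsilyl)methyl]decahydronaphthalen-3-yl acetate (C-6 configuration open, both C-3 epimers) | C[Si](C)(C)CC1(O)CC[C@@H]2C(C)(C)C(=O)C(OC(C)=O)C[C@]2(C)[C@H]1CO[Si](C)(C)C(C)(C)C
F5 | step 10 | (3R,4aS,5S,8aS)-1,1,4a-trimethyl-6-methylidene-2-oxo-5-{[(trifluoromethanesulfonyl)oxy]methyl}decahydronaphthalen-3-yl acetate | C=C1CC[C@@H]2C(C)(C)C(=O)[C@H](OC(C)=O)C[C@]2(C)[C@H]1COS(=O)(=O)C(F)(F)F
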